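**Plan**

- Cuts: after removal of five benzyl ethers, each chromanone ring C is cut at O1–C8a and C4–C4a (the 4-methoxyphenyl flavanone in the last bond-forming event). This releases both A rings as 3,5-bis(benzyloxy)benzyne and leaves a cis-fused 3,6-diaryl-furo[3,4-c]furan-1,4-dione (dilactone). The dilactone is cut at its enol-lactone C6=C6a (H2), at O5–C4, at the aroyl–C bond (Claisen) and at the aldol C–C bond, back to a succinate imide, 4-methoxybenzaldehyde and a benzoate.
- Enabling feature: each ring C is a β-aryloxy ketone O1–C2–C3–C4(=O) fused to a ring A whose C5 oxygen stands next to C4a, so ring A can arrive as an aryne that takes O1 at C8a and the acyl carbon C4 at C4a. The two O1–C2–C3–C4 units share the C3–C3'' bond, so they can be stored cross-lactonised (O1 on C4'', O1'' on C4) in one bicycle, and each acyl transfer to an aryl anion frees the alkoxide for the next.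
- Forward order: γ-lactone → aroylation → second lactone ring as enol lactone → hydrogenation → ring C of the 4-(benzyloxy)phenyl flavanone, then ring C of the 4-methoxyphenyl flavanone in the same flask → debenzylation.
- Stereochemistry: C2 and C3 come from an auxiliary-controlled syn aldol. C3'' and C2'' are set together by syn addition of H2 to the convex face of the bicyclic enol lactone (cis fusion, endo aryl). The aryne relay breaks no bond at a stereocentre, so the exo aryl of the dilactone becomes the 2,3-cis and the endo aryl the 2,3-trans flavanone.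

Key step: step 9

Assumption: 3,5-bis(benzyloxy)phenol is taken as a purchasable phenol, and the carbon between the two carbonyl groups of the β-keto lactone is treated as configurationally labile (it is drawn 3,4-trans).

**Route**

Step 1
Reactants: 1 (S)-4-benzyloxazolidin-2-one; 2 methyl 4-chloro-4-oxobutanoate
Product: 3 methyl 4-[(4S)-4-benzyl-2-oxooxazolidin-3-yl]-4-oxobutanoate
Conditions: n-BuLi, THF, −78 °C; then 2, −78 → 0 °C
Reagents that add atoms: none
Why: N-acylation of the lithiated oxazolidinone by the acid chloride (imide formation) is much faster than attack at the methyl ester and places the auxiliary on a succinate half-ester.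

Step 2
Reactants: 3 methyl 4-[(4S)-4-benzyl-2-oxooxazolidin-3-yl]-4-oxobutanoate; 4 4-methoxybenzaldehyde
Product: 6 (4S)-4-benzyl-3-{[(2S,3S)-2-(4-methoxyphenyl)-5-oxooxolan-3-yl]carbonyl}oxazolidin-2-one, via aldol adduct 5 (not isolated)
Conditions: Bu2BOTf, i-Pr2NEt, CH2Cl2, −78 → 0 °C; 4, −78 → 0 °C; pH 7 buffer, MeOH, H2O2; then PPTS (cat.), CH2Cl2, rt
Reagents that add atoms: none
Why: In this Evans syn aldol reaction the Z boron enolate of the imide should add to the aldehyde through a Zimmerman–Traxler chair on the face away from the benzyl group of the (S)-auxiliary, which sets the (S,S) syn pair that becomes C3 and C2 of the 4-methoxyphenyl flavanone, and the γ-hydroxy ester then closes to the trans γ-lactone by transesterification without touching either centre.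

Step 3
Reactants: 6 (4S)-4-benzyl-3-{[(2S,3S)-2-(4-methoxyphenyl)-5-oxooxolan-3-yl]carbonyl}oxazolidin-2-one
Product: 7 (2S,3S)-2-(4-methoxyphenyl)-5-oxooxolane-3-carboxylic acid
Conditions: LiOH, H2O2, THF–H2O, 0 °C; Na2SO3; aq. HCl to pH 2
Reagents that add atoms: hydrogen peroxide (as LiOOH), OO
Why: Hydroperoxide cleaves the exocyclic imide carbonyl selectively (standard removal of the oxazolidinone auxiliary) and the γ-lactone re-forms on acidification, so both stereocentres are carried through unchanged.

Step 4
Reactants: 7 (2S,3S)-2-(4-methoxyphenyl)-5-oxooxolane-3-carboxylic acid; 8 methyl 4-(benzyloxy)benzoate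
Product: 9 (2S,3S,4R)-4-[4-(benzyloxy)benzoyl]-2-(4-methoxyphenyl)-5-oxooxolane-3-carboxylic acid
Conditions: LiN(SiMe3)2 (3.3 equiv), THF, −78 °C; 8, −78 → 0 °C; aq. HCl
Reagents that add atoms: none
Why: In this crossed Claisen condensation the carboxylate shields the C3–H, so the lactone enolate forms only at C4 and is acylated by the non-enolisable benzoate, the product being held as its β-dicarbonyl enolate until work-up; the new C4 centre is labile and is fixed in step 6.

Step 5
Reactants: 9 (2S,3S,4R)-4-[4-(benzyloxy)benzoyl]-2-(4-methoxyphenyl)-5-oxooxolane-3-carboxylic acid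
Product: 10 (3S,3aS)-6-[4-(benzyloxy)phenyl]-3-(4-methoxyphenyl)-3,3a-dihydro-1H,4H-furo[3,4-c]furan-1,4-dione
Conditions: DCC, CH2Cl2, 0 °C → rt
Reagents that add atoms: none
Why: In this enol lactonisation of a γ-keto acid, carbodiimide activation of the carboxyl lets the enol oxygen of the β-keto lactone close the second five-membered ring (5-exo-trig O-acylation), which turns the labile centre into an sp2 carbon and ties the aroyl oxygen to the C3a side.

Step 6
Reactants: 10 (3S,3aS)-6-[4-(benzyloxy)phenyl]-3-(4-methoxyphenyl)-3,3a-dihydro-1H,4H-furo[3,4-c]furan-1,4-dione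
Product: 11 (3S,3aS,6R,6aS)-6-[4-(benzyloxy)phenyl]-3-(4-methoxyphenyl)tetrahydro-1H,4H-furo[3,4-c]furan-1,4-dione
Conditions: H2 (4 atm), Rh/Al2O3 (5% Rh), EtOAc, rt
Reagents that add atoms: none
Why: Heterogeneous syn hydrogenation of the tetrasubstituted enol lactone over rhodium, which should spare the benzyl ether and the benzylic C–O bonds, is expected to deliver both hydrogens to the convex face marked by H-3a because only that face gives a cis-fused bicycle, so C6a (cis fusion) and C6 (aryl endo) are set in one event by substrate control.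

Step 7
Reactants: 12 3,5-bis(benzyloxy)phenol
Product: 13 3,5-bis(benzyloxy)-2-bromophenol
Conditions: NBS, CH2Cl2, −78 °C
Reagents that add atoms: N-bromosuccinimide, O=C1CCC(=O)N1Br
Why: Electrophilic aromatic bromination at low temperature should go to the less hindered position ortho to the free hydroxyl, which is the position needed for the silyl shift of step 8.

Step 8
Reactants: 13 3,5-bis(benzyloxy)-2-bromophenol
Product: 16 3,5-bis(benzyloxy)-2-(trimethylsilyl)phenyl trifluoromethanesulfonate, via aryl silyl ether 14 (not isolated), via lithium silylphenolate 15 (not isolated)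
Conditions: HN(SiMe3)2, THF, 70 °C, then evaporation; n-BuLi, THF, −100 → −78 °C; Tf2O, −100 °C → rt
Reagents that add atoms: hexamethyldisilazane, C[Si](C)(C)N[Si](C)(C)C; trifluoromethanesulfonic anhydride, O=S(=O)(OS(=O)(=O)C(F)(F)F)C(F)(F)F
Why: O-silylation, bromine–lithium exchange and retro-Brook migration of silicon from oxygen to carbon give the 2-silylphenolate, which is trapped as the triflate (the standard preparation of a Kobayashi aryne precursor).

Step 9
Reactants: 11 (3S,3aS,6R,6aS)-6-[4-(benzyloxy)phenyl]-3-(4-methoxyphenyl)tetrahydro-1H,4H-furo[3,4-c]furan-1,4-dione; 16 3,5-bis(benzyloxy)-2-(trimethylsilyl)phenyl trifluoromethanesulfonate (2.6 equiv)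
Product: 20 (2S,3S)-5,7-bis(benzyloxy)-3-{(2R,3S)-5,7-bis(benzyloxy)-2-[4-(benzyloxy)phenyl]-4-oxochroman-3-yl}-2-(4-methoxyphenyl)chroman-4-one, via aryne 17 (not isolated), via lactone alkoxide 18 (not isolated), via flavanone alkoxide 19 (not isolated)
Conditions: CsF (6 equiv), NaOMe (0.3 equiv), THF, 50 °C
Reagents that add atoms: none
Why: Proposed new method: catalytic methoxide opens the more strained endo-aryl lactone of 11 to the benzylic alkoxide 18, which adds to aryne 17 at the carbon remote from the flanking benzyloxy group; the aryl anion so placed ortho to that benzyloxy group attacks the adjacent lactone carbonyl (6-exo-trig), and collapse of the tetrahedral intermediate gives the trans chromanone of 19 while it frees the second benzylic alkoxide, which repeats O-arylation and 6-exo-trig acyl capture at the methyl ester to close ring C of the 4-methoxyphenyl flavanone (new O1–C8a and C4–C4a bonds) and returns methoxide. The closest known reaction types are the aryne annulation of salicylates to xanthones (O-arylation, then intramolecular acyl substitution by the aryl anion) and the acyl-alkylation of arynes by β-keto esters; new here are the aliphatic β-hydroxy acyl donor and the lactone leaving group that carries the chain from one ring to the next. No stereocentre is formed: C2, C3, C3'' and C2'' keep the configuration of 11, because only O–aryl and acyl–aryl bonds are made. The step needs regioselective addition to the unsymmetrical aryne, which the inductive effect of the benzyloxy group next to the aryne bond secures (oxygen to C8a, anion at C4a), and six- over seven-membered acyl capture, which the 1,3 spacing of oxygen and carbonyl in each aldol unit secures. It also needs each alkoxide to be arylated before retro-aldol cleavage or enolisation of the first chromanone, which is why the alkoxide is kept at catalytic level and no proton source is added. If the other lactone opens first, the same product should form by the reverse order of ring closures.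

Step 10
Reactants: 20 (2S,3S)-5,7-bis(benzyloxy)-3-{(2R,3S)-5,7-bis(benzyloxy)-2-[4-(benzyloxy)phenyl]-4-oxochroman-3-yl}-2-(4-methoxyphenyl)chroman-4-one
Product: 21 (2S,3S)-3-[(2R,3S)-5,7-dihydroxy-2-(4-hydroxyphenyl)-4-oxochroman-3-yl]-5,7-dihydroxy-2-(4-methoxyphenyl)chroman-4-one
Conditions: H2 (1 atm), Pd/C (10% Pd), EtOAc–MeOH, rt
Reagents that add atoms: none
Why: Catalytic hydrogenolysis should cleave the five benzyl aryl ethers under neutral conditions that neither enolise C3 or C3'' nor touch the methyl ether, so the cis and the trans flavanone are delivered unchanged.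

**Compound list**

1 | (S)-4-benzyloxazolidin-2-one | O=C1N[C@@H](Cc2ccccc2)CO1 | starting material
2 | methyl 4-chloro-4-oxobutanoate | COC(=O)CCC(=O)Cl | starting material
3 | methyl 4-[(4S)-4-benzyl-2-oxooxazolidin-3-yl]-4-oxobutanoate | COC(=O)CCC(=O)N1[C@@H](Cc2ccccc2)COC1=O | intermediate
4 | 4-methoxybenzaldehyde | COc1ccc(C=O)cc1 | starting material
5 | methyl (3S,4S)-3-{[(4S)-4-benzyl-2-oxooxazolidin-3-yl]carbonyl}-4-hydroxy-4-(4-methoxyphenyl)butanoate (syn aldol adduct) | COc1ccc([C@@H](O)[C@@H](C(=O)N2[C@@H](Cc3ccccc3)COC2=O)CC(=O)OC)cc1 | intermediate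
6 | (4S)-4-benzyl-3-{[(2S,3S)-2-(4-methoxyphenyl)-5-oxooxolan-3-yl]carbonyl}oxazolidin-2-one (2,3-trans lactone) | COc1ccc([C@H]2OC(=O)C[C@@H]2C(=O)N2[C@@H](Cc3ccccc3)COC2=O)cc1 | intermediate
7 | (2S,3S)-2-(4-methoxyphenyl)-5-oxooxolane-3-carboxylic acid | COc1ccc([C@H]2OC(=O)C[C@@H]2C(=O)O)cc1 | intermediate
8 | methyl 4-(benzyloxy)benzoate | COC(=O)c1ccc(OCc2ccccc2)cc1 | starting material
9 | (2S,3S,4R)-4-[4-(benzyloxy)benzoyl]-2-(4-methoxyphenyl)-5-oxooxolane-3-carboxylic acid (C4 labile, drawn 3,4-trans) | COc1ccc([C@H]2OC(=O)[C@@H](C(=O)c3ccc(OCc4ccccc4)cc3)[C@@H]2C(=O)O)cc1 | intermediate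
10 | (3S,3aS)-6-[4-(benzyloxy)phenyl]-3-(4-methoxyphenyl)-3,3a-dihydro-1H,4H-furo[3,4-c]furan-1,4-dione (bicyclic enol lactone) | COc1ccc([C@H]2OC(=O)C3=C(c4ccc(OCc5ccccc5)cc4)OC(=O)[C@H]23)cc1 | intermediate
11 | (3S,3aS,6R,6aS)-6-[4-(benzyloxy)phenyl]-3-(4-methoxyphenyl)tetrahydro-1H,4H-furo[3,4-c]furan-1,4-dione (cis-fused, 3-aryl exo, 6-aryl endo) | COc1ccc([C@H]2OC(=O)[C@H]3[C@@H]2C(=O)O[C@H]3c2ccc(OCc3ccccc3)cc2)cc1 | intermediate
12 | 3,5-bis(benzyloxy)phenol | Oc1cc(OCc2ccccc2)cc(OCc2ccccc2)c1 | starting material
13 | 3,5-bis(benzyloxy)-2-bromophenol | Oc1cc(OCc2ccccc2)cc(OCc2ccccc2)c1Br | intermediate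
14 | [3,5-bis(benzyloxy)-2-bromophenoxy]trimethylsilane | C[Si](C)(C)Oc1cc(OCc2ccccc2)cc(OCc2ccccc2)c1Br | intermediate
15 | lithium 3,5-bis(benzyloxy)-2-(trimethylsilyl)phenolate | [Li]Oc1cc(OCc2ccccc2)cc(OCc2ccccc2)c1[Si](C)(C)C | intermediate
16 | 3,5-bis(benzyloxy)-2-(trimethylsilyl)phenyl trifluoromethanesulfonate | C[Si](C)(C)c1c(OS(=O)(=O)C(F)(F)F)cc(OCc2ccccc2)cc1OCc1ccccc1 | intermediate
17 | 3,5-bis(benzyloxy)benzyne (1,2-didehydro-3,5-bis(benzyloxy)benzene) | C1#CC(OCc2ccccc2)=CC(OCc2ccccc2)=C1 | intermediate
18 | methyl (2S,3S,4S)-4-{(R)-[4-(benzyloxy)phenyl](hydroxy)methyl}-2-(4-methoxyphenyl)-5-oxooxolane-3-carboxylate (present as its alkoxide) | COc1ccc([C@H]2OC(=O)[C@H]([C@@H](O)c3ccc(OCc4ccccc4)cc3)[C@@H]2C(=O)OC)cc1 | intermediate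
19 | methyl (2S,3S)-2-{(2R,3S)-5,7-bis(benzyloxy)-2-[4-(benzyloxy)phenyl]-4-oxochroman-3-yl}-3-hydroxy-3-(4-methoxyphenyl)propanoate (present as its alkoxide) | COc1ccc([C@@H](O)[C@@H](C(=O)OC)[C@@H]2C(=O)c3c(OCc4ccccc4)cc(OCc4ccccc4)cc3O[C@H]2c2ccc(OCc3ccccc3)cc2)cc1 | intermediate
20 | (2S,3S)-5,7-bis(benzyloxy)-3-{(2R,3S)-5,7-bis(benzyloxy)-2-[4-(benzyloxy)phenyl]-4-oxochroman-3-yl}-2-(4-methoxyphenyl)chroman-4-one | COc1ccc([C@H]2Oc3cc(OCc4ccccc4)cc(OCc4ccccc4)c3C(=O)[C@H]2[C@@H]2C(=O)c3c(OCc4ccccc4)cc(OCc4ccccc4)cc3O[C@H]2c2ccc(OCc3ccccc3)cc2)cc1 | intermediate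
21 | (2S,3S)-3-[(2R,3S)-5,7-dihydroxy-2-(4-hydroxyphenyl)-4-oxochroman-3-yl]-5,7-dihydroxy-2-(4-methoxyphenyl)chroman-4-one (2,3-cis in the methoxyphenyl unit, 2,3-trans in the hydroxyphenyl unit) | COc1ccc([C@H]2Oc3cc(O)cc(O)c3C(=O)[C@H]2[C@@H]2C(=O)c3c(O)cc(O)cc3O[C@H]2c2ccc(O)cc2)cc1 | target

**Count and risks**

Total step count: 10. Longest linear sequence: 8 (steps 1 to 6, 9 and 10); steps 7 and 8 make the aryne precursor.

Steps most likely to fail:

- Step 9. The aryl anion may be protonated before it reaches the acyl group, the benzylic alkoxides may undergo retro-aldol cleavage, or the first chromanone may be enolised and opened by base before the second ring closes. The fallback sets out from 11 and returns at 20. 2-Fluoro-4,6-bis(benzyloxy)phenyllithium (from 1-fluoro-3,5-bis(benzyloxy)benzene and n-BuLi at −78 °C, 2.2 equiv) is added once to each lactone carbonyl, which after work-up should give the bis(2-fluoroaryl) diketo diol F1. KOt-Bu in THF then closes both chromanone rings by intramolecular nucleophilic aromatic substitution, each alkoxide displacing the fluoride ortho to the ketone that stands β to it.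
- Step 6. Hydrogen may be delivered to the wrong face, the double bond may migrate to the ring fusion before reduction, or a benzylic C–O bond may be hydrogenolysed. The fallback sets out from 9 and returns at 11 without the enol lactone. Esterification with TMSCHN2 gives the keto lactone methyl ester F2. Asymmetric transfer hydrogenation of the aryl ketone with RuCl(p-cymene)[(R,R)-TsDPEN] and HCO2H/Et3N should set the carbinol by catalyst control and give the hydroxy lactone F3 (drawn as the 3,4-trans epimer). DBU in toluene then epimerises the centre α to the lactone carbonyl, and only the 3,4-cis epimer can close onto the methyl ester, which funnels the material to 11.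
- Step 4. The enolate may be acylated on oxygen, the lactone may be opened by the methoxide that is released, or proton transfer may quench the dianion. The fallback sets out from 7 and returns at 9. The same dianion is added to 4-(benzyloxy)benzaldehyde (aldol addition) to give the hydroxy acid F4 as a mixture at the carbinol, and Dess–Martin periodinane oxidises the secondary alcohol to the ketone of 9.

**Further compounds**

F1 | step 9 | (2S,3S)-1,4-bis[2,4-bis(benzyloxy)-6-fluorophenyl]-2-{(R)-[4-(benzyloxy)phenyl](hydroxy)methyl}-3-[(S)-hydroxy(4-methoxyphenyl)methyl]butane-1,4-dione | COc1ccc([C@@H](O)[C@@H](C(=O)c2c(F)cc(OCc3ccccc3)cc2OCc2ccccc2)[C@H](C(=O)c2c(F)cc(OCc3ccccc3)cc2OCc2ccccc2)[C@@H](O)c2ccc(OCc3ccccc3)cc2)cc1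
F2 | step 6 | methyl (2S,3S,4R)-4-[4-(benzyloxy)benzoyl]-2-(4-methoxyphenyl)-5-oxooxolane-3-carboxylate (C4 labile) | COc1ccc([C@H]2OC(=O)[C@@H](C(=O)c3ccc(OCc4ccccc4)cc3)[C@@H]2C(=O)OC)cc1
F3 | step 6 | methyl (2S,3S,4R)-4-{(R)-[4-(benzyloxy)phenyl](hydroxy)methyl}-2-(4-methoxyphenyl)-5-oxooxolane-3-carboxylate | COc1ccc([C@H]2OC(=O)[C@@H]([C@@H](O)c3ccc(OCc4ccccc4)cc3)[C@@H]2C(=O)OC)cc1
F4 | step 4 | (2S,3S,4R)-4-{[4-(benzyloxy)phenyl](hydroxy)methyl}-2-(4-methoxyphenyl)-5-oxooxolane-3-carboxylic acid (mixture at the carbinol) | COc1ccc([C@H]2OC(=O)[C@@H](C(O)c3ccc(OCc4ccccc4)cc3)[C@@H]2C(=O)O)cc1
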